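Rings: A/C = the 5,7-dihydroxychromone unit, B/D = benzene and dihydropyran rings of the chroman, A'/C'/B' = the apigenin unit.
Cuts, in retrosynthetic order: five O–MOM bonds; C2 (ring C)–C6 (ring B); C6–B back to C6–H; the biaryl bond C8 (ring B)–C8 (ring A'); C8–I and C8–B; O–CMe2 of ring D.
Forward: both benzopyranones are bought intact (apigenin, 5,7-dihydroxychromone). Only ring D is closed (step 1). The blocks are then joined as apigenin C8 + chroman C8 (Suzuki–Miyaura), followed by chroman C6 + chromone C2 (oxidative boron-Heck).
Enabling features: in ring C, O1–C2(H)=C3(H)–C4=O is an unsubstituted, polarised vinylogous ester. An aryl–palladium species therefore delivers its aryl group to C2, and the ring re-forms by loss of C2–H, so the chromone needs no halogen. In ring B, once C8 is arylated, C6–H is the only aromatic C–H of the molecule flanked by two C–H. Steric iridium borylation places a temporary boron there, and that boron leaves in the key step.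
Stereochemistry: the target has no stereocentre, and the transient sp3 atoms C2/C3 of ring C are flattened again within the key step.
Key step: step 8

Assumption: the SMILES defines no stereo-element, so the tri-ortho-substituted biaryl axis is treated as configurationally undefined and no axial control is attempted.

Step 1
Reactants: 1 dihydrocoumarin (chroman-2-one)
Product: 3 2,2-dimethylchroman, via open-chain diol 2 (not isolated)
Conditions: MeMgBr (excess), THF, 0 °C to rt; 1 M HCl quench; crude 2, cat. p-TsOH·H2O, toluene, reflux (Dean–Stark)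
Reagents that add atoms: methylmagnesium bromide C[Mg]Br
Why: Double Grignard addition to the lactone carbonyl gives the phenol/tertiary alcohol, and acid-catalysed cyclodehydration (tertiary cation trapped by the phenol oxygen, six-membered ring) closes ring D with unambiguous regiochemistry, because the ortho C–C bond is already present in 1.

Step 2
Reactants: 3 2,2-dimethylchroman
Product: 5 2-(2,2-dimethylchroman-8-yl)-4,4,5,5-tetramethyl-1,3,2-dioxaborolane, via aryllithium 4 (not isolated)
Conditions: n-BuLi, TMEDA, Et2O, 0 °C to rt; iPrOBpin, −78 °C to rt; 1 M HCl quench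
Reagents that add atoms: 2-isopropoxy-4,4,5,5-tetramethyl-1,3,2-dioxaborolane (iPrOBpin) CC(C)OB1OC(C)(C)C(C)(C)O1
Why: Directed ortho-metalation, in which the ring oxygen is the only directing group and C8–H the only position ortho to it, should lithiate C8 as in anisole-type ethers, and the aryllithium is trapped by alkoxide displacement at boron.

Step 3
Reactants: 6 apigenin
Product: 7 5,7-bis(methoxymethoxy)-2-[4-(methoxymethoxy)phenyl]-4H-chromen-4-one
Conditions: NaH, MOMCl, DMF, 0 °C to rt
Reagents that add atoms: chloromethyl methyl ether (MOMCl) COCCl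
Why: Williamson-type O-alkylation of all three phenoxides (NaH also frees the chelated 5-OH) installs a group that carries no aromatic C–H to disturb step 6 and that leaves under acid mild enough for the tertiary ether of ring D.

Step 4
Reactants: 7 apigenin tris-MOM ether
Product: 8 8-iodo-5,7-bis(methoxymethoxy)-2-[4-(methoxymethoxy)phenyl]-4H-chromen-4-one
Conditions: NIS, DMF, rt to 50 °C, dark
Reagents that add atoms: N-iodosuccinimide O=C1CCC(=O)N1I
Why: Neutral electrophilic aromatic iodination should hit ring A', the most electron-rich ring, at C8 (flanked by one OMOM and the ring oxygen) rather than at C6 (between two OMOM groups), as is typical of 5,7-dialkoxyflavones, while the acetals survive the acid-free medium.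

Step 5
Reactants: 8 8-iodoflavone; 5 chroman-8-boronate
Product: 9 8-(2,2-dimethylchroman-8-yl)-5,7-bis(methoxymethoxy)-2-[4-(methoxymethoxy)phenyl]-4H-chromen-4-one
Conditions: Pd(OAc)2, SPhos, K3PO4, toluene/H2O, 90 °C
Reagents that add atoms: none
Why: Suzuki–Miyaura coupling with a bulky electron-rich biarylphosphine on zerovalent palladium is suited to tri-ortho-substituted biaryls, C–I is the only site for oxidative addition, and the flavone and MOM ethers tolerate aqueous phosphate.

Step 6
Reactants: 9 8-(chroman-8-yl)flavone
Product: 10 8-[2,2-dimethyl-6-(4,4,5,5-tetramethyl-1,3,2-dioxaborolan-2-yl)chroman-8-yl]-5,7-bis(methoxymethoxy)-2-[4-(methoxymethoxy)phenyl]-4H-chromen-4-one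
Conditions: [Ir(OMe)(cod)]2 (cat.), 4,4'-di-tert-butyl-2,2'-bipyridine (cat.), B2pin2, THF, 80 °C
Reagents that add atoms: bis(pinacolato)diboron CC1(C)OB(OC1(C)C)B1OC(C)(C)C(C)(C)O1
Why: Sterically governed iridium-catalysed aromatic C–H borylation should select C6–H of ring B, the only C–H with two hydrogen neighbours, since C5–H and C7–H of ring B, C6–H of ring A', C3–H of ring C' and all four C–H of ring B' each have an ortho substituent.

Step 7
Reactants: 11 5,7-dihydroxy-4H-chromen-4-one
Product: 12 5,7-bis(methoxymethoxy)-4H-chromen-4-one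
Conditions: NaH, MOMCl, DMF, 0 °C to rt
Reagents that add atoms: chloromethyl methyl ether (MOMCl) COCCl
Why: Williamson-type O-alkylation of both phenoxides proceeds without a nucleophilic oxygen base in the flask, so the base-sensitive unsubstituted C2 of the chromone is not attacked.

Step 8
Reactants: 10 arylboronate; 12 5,7-bis(methoxymethoxy)chromone
Product: 13 8-{6-[5,7-bis(methoxymethoxy)-4-oxo-4H-chromen-2-yl]-2,2-dimethylchroman-8-yl}-5,7-bis(methoxymethoxy)-2-[4-(methoxymethoxy)phenyl]-4H-chromen-4-one
Conditions: Pd(O2CCF3)2 (cat.), 5-nitro-1,10-phenanthroline (cat.), O2 (1 atm), DMSO, 100 °C; 12 in excess, 10 added slowly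
Reagents that add atoms: none
Why: Transmetalation of the unhindered C6–B bond of 10 to phenanthroline-ligated divalent palladium trifluoroacetate gives an aryl–palladium species that adds syn across C2=C3 of 12, aryl to C2 and palladium to C3 as a C/O-bound enolate; face exchange through the O-bound form brings palladium syn to C2–H, β-hydride elimination restores the 4-pyranone ring, and O2 returns zerovalent palladium to the divalent state. The closest known reaction type is the oxidative boron-Heck arylation of chromones and chroman-4-ones with arylboronic acids or pinacol esters, which gives flavones directly. No ring is closed and no stereocentre survives, because the transient sp3 atoms C2 and C3 are flattened again in the same operation, and protonolysis of the enolate is no dead end since the same catalyst system dehydrogenates chroman-4-ones. Regioselectivity (C2, not C3) follows from the polarisation O1–C2=C3–C4=O, which makes C2 the β-carbon of a vinylogous ester and lets palladium end next to the carbonyl group. Chemoselectivity between the two pyranone rings present is secured by substitution, since C2 of ring C' in 10 already bears an aryl group and only the C2(H)=C3(H) bond of 12 can insert and then eliminate. Homocoupling and protodeboronation of the valuable partner are held down by the excess of 12 and the slow addition of 10.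

Step 9
Reactants: 13 penta-MOM ether
Product: 14 8-[6-(5,7-dihydroxy-4-oxo-4H-chromen-2-yl)-2,2-dimethylchroman-8-yl]-5,7-dihydroxy-2-(4-hydroxyphenyl)-4H-chromen-4-one (CNP0127025.0)
Conditions: 3 M aq. HCl, MeOH/THF, 55 °C
Reagents that add atoms: none
Why: Acid-catalysed acetal solvolysis removes all five MOM groups while methanol traps the formaldehyde equivalent as its acetal away from the free phloroglucinol-type rings, ring D survives as the acid-stable closed form of its own ring-opened cation, and the conditions are far milder than those of a Wessely–Moser isomerisation.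

Compound list
1 | dihydrocoumarin (chroman-2-one) | O=C1CCc2ccccc2O1 | starting material
2 | 2-(3-hydroxy-3-methylbutyl)phenol | CC(C)(O)CCc1ccccc1O | intermediate
3 | 2,2-dimethylchroman | CC1(C)CCc2ccccc2O1 | intermediate
4 | (2,2-dimethylchroman-8-yl)lithium | [Li]c1cccc2c1OC(C)(C)CC2 | intermediate
5 | 2-(2,2-dimethylchroman-8-yl)-4,4,5,5-tetramethyl-1,3,2-dioxaborolane | CC1(C)CCc2cccc(B3OC(C)(C)C(C)(C)O3)c2O1 | intermediate
6 | apigenin | O=c1cc(-c2ccc(O)cc2)oc2cc(O)cc(O)c12 | starting material
7 | 5,7-bis(methoxymethoxy)-2-[4-(methoxymethoxy)phenyl]-4H-chromen-4-one | COCOc1ccc(-c2cc(=O)c3c(OCOC)cc(OCOC)cc3o2)cc1 | intermediate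
8 | 8-iodo-5,7-bis(methoxymethoxy)-2-[4-(methoxymethoxy)phenyl]-4H-chromen-4-one | COCOc1ccc(-c2cc(=O)c3c(OCOC)cc(OCOC)c(I)c3o2)cc1 | intermediate
9 | 8-(2,2-dimethylchroman-8-yl)-5,7-bis(methoxymethoxy)-2-[4-(methoxymethoxy)phenyl]-4H-chromen-4-one | CC1(C)CCc2cccc(-c3c(OCOC)cc(OCOC)c4c(=O)cc(-c5ccc(OCOC)cc5)oc34)c2O1 | intermediate
10 | C6-pinacolboronate of 9 | CC1(C)CCc2cc(B3OC(C)(C)C(C)(C)O3)cc(-c3c(OCOC)cc(OCOC)c4c(=O)cc(-c5ccc(OCOC)cc5)oc34)c2O1 | intermediate
11 | 5,7-dihydroxy-4H-chromen-4-one | O=c1ccoc2cc(O)cc(O)c12 | starting material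
12 | 5,7-bis(methoxymethoxy)-4H-chromen-4-one | COCOc1cc(OCOC)c2c(=O)ccoc2c1 | intermediate
13 | penta-MOM ether of the target | CC1(C)CCc2cc(-c3cc(=O)c4c(OCOC)cc(OCOC)cc4o3)cc(-c3c(OCOC)cc(OCOC)c4c(=O)cc(-c5ccc(OCOC)cc5)oc34)c2O1 | intermediate
14 | CNP0127025.0 | CC1(C)CCc2cc(-c3cc(=O)c4c(O)cc(O)cc4o3)cc(-c3c(O)cc(O)c4c(=O)cc(-c5ccc(O)cc5)oc34)c2O1 | target

Total steps: 9. Longest linear sequence: 6 (steps 1, 2, 5, 6, 8, 9, or equally steps 3, 4, 5, 6, 8, 9).

Steps most likely to fail

1. Step 8.
- Risk: migratory insertion into the electron-rich 5,7-dialkoxychromone may be slow. Oxidative homocoupling, protodeboronation and C–B oxidation of the boronate under O2 could then take over, and acetal loss at 100 °C may blur the product.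
- Fallback: it sets out from 10 and 12 and comes back at 13. It separates bond formation from oxidation.
- The pinacol ester is cleaved (NaIO4, NH4OAc, acetone/H2O, rt) to the free arylboronic acid F1.
- A redox-neutral 1,4-addition under monovalent rhodium catalysis ([Rh(OH)(cod)]2, toluene/H2O, 40 °C, argon) to 12 gives the racemic flavanone F2, with ring C partly saturated.
- With no boron left in the flask, aerobic dehydrogenation (Pd(O2CCF3)2, DMSO, O2, 80–100 °C) aromatises ring C to 13.

2. Step 6.
- Risk: the catalyst may be tied up by the carbonyl/5-OMOM region of the flavone. Alternatively, borylation may spill over to the positions ortho to OMOM on ring B' once the reaction is forced.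
- Fallback: it sets out from 3, uses 8, and comes back at 10. It carries a halogen at C6 from the start instead of relying on C–H selection.
- Para-chlorination (SO2Cl2, CH2Cl2, 0 °C) gives 6-chloro-2,2-dimethylchroman F3.
- Bromination at the remaining ortho position (NBS, MeCN, rt) gives 8-bromo-6-chloro-2,2-dimethylchroman F4.
- C–Br-selective Miyaura borylation (Pd(dppf)Cl2, B2pin2, KOAc, dioxane, 80 °C) gives the 6-chlorochroman-8-boronate F5.
- Suzuki–Miyaura coupling with 8, using a catalyst that leaves C–Cl alone (Pd(PPh3)4, K3PO4, dioxane/H2O, 90 °C), gives the 6-chloro biaryl F6.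
- Miyaura borylation of the aryl chloride (Pd2(dba)3, XPhos, B2pin2, KOAc, dioxane, 100 °C) returns to 10.

3. Step 5.
- Risk: transmetalation of the ortho-oxygenated pinacol boronate to the doubly ortho-substituted aryl–palladium iodide may be slow. Protodeboronation and hydrodeiodination would then compete in the hot aqueous base.
- Fallback: it sets out from 3 (through 4), uses 8, and comes back at 9. It replaces boron by zinc and removes base and water altogether.
- The aryllithium 4 is transmetalated with ZnCl2 (THF, 0 °C) to (2,2-dimethylchroman-8-yl)zinc chloride F7.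
- F7 is joined to 8 by Negishi coupling (Pd2(dba)3, RuPhos, THF, 60 °C). The flavone carbonyl group tolerates the organozinc reagent.

Further compounds
F1 | step 8 | boronic acid corresponding to 10 | CC1(C)CCc2cc(B(O)O)cc(-c3c(OCOC)cc(OCOC)c4c(=O)cc(-c5ccc(OCOC)cc5)oc34)c2O1
F2 | step 8 | racemic 2,3-dihydro (flavanone) form of 13, saturated in ring C | CC1(C)CCc2cc(C3CC(=O)c4c(OCOC)cc(OCOC)cc4O3)cc(-c3c(OCOC)cc(OCOC)c4c(=O)cc(-c5ccc(OCOC)cc5)oc34)c2O1
F3 | step 6 | 6-chloro-2,2-dimethylchroman | CC1(C)CCc2cc(Cl)ccc2O1
F4 | step 6 | 8-bromo-6-chloro-2,2-dimethylchroman | CC1(C)CCc2cc(Cl)cc(Br)c2O1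
F5 | step 6 | 2-(6-chloro-2,2-dimethylchroman-8-yl)-4,4,5,5-tetramethyl-1,3,2-dioxaborolane | CC1(C)CCc2cc(Cl)cc(B3OC(C)(C)C(C)(C)O3)c2O1
F6 | step 6 | 8-(6-chloro-2,2-dimethylchroman-8-yl)-5,7-bis(methoxymethoxy)-2-[4-(methoxymethoxy)phenyl]-4H-chromen-4-one | CC1(C)CCc2cc(Cl)cc(-c3c(OCOC)cc(OCOC)c4c(=O)cc(-c5ccc(OCOC)cc5)oc34)c2O1
F7 | step 5 | (2,2-dimethylchroman-8-yl)zinc chloride | CC1(C)CCc2cccc([Zn]Cl)c2O1
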